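**Plan**

- Retrosynthesis: the butenolide is opened at C13=C14 to a C13 ketone whose C16 oxygen carries a diethylphosphonoacetate. The C16–O bond is then cut (carboxylate plus bromomethyl ketone), C16–Br goes back to a C13 methyl ketone, and the ring B pattern (6β-OAc, C8=C9) goes back to a 6-ketone with an exocyclic C8=C17 olefin.
- Feature used: the five-membered lactone (C13, C14, C15, ring O, C16) has its olefin carbon C13 bonded to the O-linked C16, which is the retron of an intramolecular olefination of an α-acyloxy ketone. Rings A and B with C1–C13, C16–C20 and an oxygen on C6 are already present in larixol 1.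
- Forward: rings A and B come intact from 1. The side chain is cut to the methyl ketone and masked, ring B is adjusted (C6 oxidation, olefin migration to C8=C9, reduction, acetylation), C16 is brominated and esterified with diethylphosphonoacetic acid 2, and the lactone, the only ring made, closes last.
- Stereochemistry: C5 and C10 are those of 1. C6 is inverted from 6α to 6β by oxidation and α-face hydride delivery. The C9 and C13 stereocenters of 1 are erased on the way.

Key step: step 10

Assumption: larixol is taken as a purchasable natural product; labdane numbering is used, and the target SMILES is read as 5α-H, 10β-CH3 and a 6β (axial) acetate, the opposite C6 configuration to larixol.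

**Route**

Step 1
Reactants: 1 larixol, (13S)-labda-8(17),14-diene-6α,13-diol
Product: 3 hydroxy ketone 6α-hydroxy-14,15-dinorlabd-8(17)-en-13-one
Conditions: KMnO4, BnEt3NCl (cat.), CH2Cl2/H2O, 0 °C → rt
Reagents that add atoms: none
Why: Permanganate degradation of a tertiary vinyl carbinol: the monosubstituted C14=C15 bond is hydroxylated and the C13–C14 bond of the resulting glycol is cleaved faster than the hindered C8=C17 bond reacts, the usual way from 13-hydroxylabd-14-enes to 14,15-dinor-13-ketones, with the C13 hydroxyl oxygen becoming the carbonyl oxygen.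

Step 2
Reactants: 3 hydroxy ketone 6α-hydroxy-14,15-dinorlabd-8(17)-en-13-one
Product: 4 ketal alcohol 13,13-(ethylenedioxy)-14,15-dinorlabd-8(17)-en-6α-ol
Conditions: ethylene glycol, PPTS (cat.), benzene, reflux, Dean–Stark
Reagents that add atoms: ethylene glycol, OCCO
Why: Acid-catalyzed ketalization with azeotropic water removal converts the unhindered methyl ketone into a dioxolane that shields C13 from the butoxide and hydride of steps 4 and 5, while the weak acid leaves the exocyclic olefin in place.

Step 3
Reactants: 4 ketal alcohol 13,13-(ethylenedioxy)-14,15-dinorlabd-8(17)-en-6α-ol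
Product: 5 ketal ketone 13,13-(ethylenedioxy)-14,15-dinorlabd-8(17)-en-6-one
Conditions: Dess–Martin periodinane, pyridine, CH2Cl2, 0 °C → rt
Reagents that add atoms: none
Why: Dess–Martin oxidation of the equatorial secondary alcohol under buffered, non-acidic conditions spares the dioxolane; any drift of the olefin into conjugation is harmless because step 4 equilibrates all olefin isomers.

Step 4
Reactants: 5 ketal ketone 13,13-(ethylenedioxy)-14,15-dinorlabd-8(17)-en-6-one
Product: 7 β,γ-unsaturated ketone 13,13-(ethylenedioxy)-14,15-dinorlabd-8-en-6-one, via potassium dienolate 6 (not isolated)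
Conditions: KOt-Bu (excess), degassed t-BuOH, rt; then inverse quench into 10% aq. AcOH, 0 °C
Reagents that add atoms: none
Why: Deconjugative isomerization through an extended enolate (the 4-en-3-one to 5-en-3-one protocol of steroids, isophorone to β-isophorone): excess butoxide should equilibrate 5 and its conjugated 7-ene isomer to the more substituted endocyclic dienolate 6, whose kinetic protonation at the α-carbon C7 leaves the tetrasubstituted C8=C9 bond, while C5 keeps the more stable trans ring fusion.

Step 5
Reactants: 7 β,γ-unsaturated ketone 13,13-(ethylenedioxy)-14,15-dinorlabd-8-en-6-one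
Product: 8 axial alcohol 13,13-(ethylenedioxy)-14,15-dinorlabd-8-en-6β-ol
Conditions: LiAlH4, THF, −78 → 0 °C; then H2O
Reagents that add atoms: none
Why: Hydride reduction under steric approach control: the β-face of C6 is screened by the syn-axial C19 and C20 methyl groups, so hydride should enter from the α-face and set the axial 6β-alcohol, and the cold aprotic medium should reduce the ketone before it can reconjugate.

Step 6
Reactants: 8 axial alcohol 13,13-(ethylenedioxy)-14,15-dinorlabd-8-en-6β-ol
Product: 9 ketal acetate 6β-acetoxy-13,13-(ethylenedioxy)-14,15-dinorlabd-8-ene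
Conditions: Ac2O, DMAP, Et3N, CH2Cl2, rt → 40 °C
Reagents that add atoms: acetic anhydride, CC(=O)OC(C)=O
Why: DMAP-catalyzed acyl transfer is the standard acetylation of a hindered axial secondary alcohol and retains the C6 configuration because the C6–O bond is not touched.

Step 7
Reactants: 9 ketal acetate 6β-acetoxy-13,13-(ethylenedioxy)-14,15-dinorlabd-8-ene
Product: 10 acetoxy ketone 6β-acetoxy-14,15-dinorlabd-8-en-13-one
Conditions: 1 M aq. HCl, THF, rt
Reagents that add atoms: water, O
Why: Mild acid hydrolysis of the dioxolane; the secondary acetate and the tetrasubstituted olefin, which already sits in the thermodynamic position of ring B, should be stable to dilute acid at room temperature.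

Step 8
Reactants: 10 acetoxy ketone 6β-acetoxy-14,15-dinorlabd-8-en-13-one
Product: 13 bromo ketone 6β-acetoxy-16-bromo-14,15-dinorlabd-8-en-13-one, via lithium enolate 11 (not isolated), via trimethylsilyl enol ether 12 (not isolated)
Conditions: LiN(SiMe3)2 (1.1 equiv), THF, −78 °C; Me3SiCl, −78 → 0 °C; then NBS, −78 → 0 °C
Reagents that add atoms: N-bromosuccinimide, O=C1CCC(=O)N1Br
Why: Kinetic deprotonation of a methyl ketone by a hindered amide at −78 °C occurs at the methyl group C16 and faster than at the acetate, silylation fixes that regiochemistry, and bromination of the silyl enol ether by NBS should be much faster than attack on the hindered C8=C9 bond.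

Step 9
Reactants: 13 bromo ketone 6β-acetoxy-16-bromo-14,15-dinorlabd-8-en-13-one; 2 diethylphosphonoacetic acid
Product: 14 phosphonoacetate 6β-acetoxy-16-[(diethoxyphosphoryl)acetoxy]-14,15-dinorlabd-8-en-13-one
Conditions: 2 (1.3 equiv), Cs2CO3 (0.6 equiv), DMF, 0 °C → rt
Reagents that add atoms: none
Why: SN2 displacement of a primary α-keto bromide by a cesium carboxylate; with the acid in slight excess over carbonate no base strong enough to deprotonate the phosphonate is present, so 14 should be isolable.

Step 10
Reactants: 14 phosphonoacetate 6β-acetoxy-16-[(diethoxyphosphoryl)acetoxy]-14,15-dinorlabd-8-en-13-one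
Product: 15 target 6β-acetoxylabda-8,13-dien-15,16-olide
Conditions: LiCl, DBU, MeCN, rt, high dilution
Reagents that add atoms: none
Why: LiCl coordinates the phosphoryl and ester carbonyl oxygens of 14, which lets the amidine DBU deprotonate C14; the carbanion adds to the C13 ketone, the β-oxido phosphonate closes to an oxaphosphetane and syn-elimination of diethyl phosphate leaves the C13=C14 bond. The closest known reaction type is the intramolecular Horner–Wadsworth–Emmons olefination of α-(phosphonoacetoxy) ketones under Masamune–Roush conditions, the standard construction of β-substituted butenolides such as the cardenolide ring. The lactone ring (C13, C14, C15, ring O, C16) is closed by the C14-to-C13 addition, a 5-exo-trig attack on the carbonyl group, and the ring fixes the olefin geometry. No stereocenter is formed, and C5, C6 and C10 are remote from the reacting atoms. The selectivity needed is chemoselectivity for the ketone over the two ester carbonyls and over loss of the acyloxy group: only the ketone lies within five-membered reach of C14, it sits on an unhindered two-carbon arm, and the LiCl/DBU pair is too mild to cleave the hindered acetate or to shift the C8=C9 bond.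

**Compound list**

1 | larixol, (13S)-labda-8(17),14-diene-6α,13-diol (5α-H, 9α-H, 10β-CH3) | O[C@H]1CC(=C)[C@H](CC[C@](C)(O)C=C)[C@@]2(C)CCCC(C)(C)[C@H]12 | starting material
2 | diethylphosphonoacetic acid, 2-(diethoxyphosphoryl)acetic acid | OC(=O)CP(=O)(OCC)OCC | starting material
3 | 6α-hydroxy-14,15-dinorlabd-8(17)-en-13-one | O[C@H]1CC(=C)[C@H](CCC(C)=O)[C@@]2(C)CCCC(C)(C)[C@H]12 | intermediate
4 | 13,13-(ethylenedioxy)-14,15-dinorlabd-8(17)-en-6α-ol | O[C@H]1CC(=C)[C@H](CCC3(C)OCCO3)[C@@]2(C)CCCC(C)(C)[C@H]12 | intermediate
5 | 13,13-(ethylenedioxy)-14,15-dinorlabd-8(17)-en-6-one | O=C1CC(=C)[C@H](CCC3(C)OCCO3)[C@@]2(C)CCCC(C)(C)[C@H]12 | intermediate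
6 | potassium 13,13-(ethylenedioxy)-14,15-dinorlabda-6,8-dien-6-olate (dienolate, formed in the flask in step 4) | [K+].[O-]C1=CC(C)=C(CCC3(C)OCCO3)[C@@]2(C)CCCC(C)(C)[C@H]12 | intermediate
7 | 13,13-(ethylenedioxy)-14,15-dinorlabd-8-en-6-one | O=C1CC(C)=C(CCC3(C)OCCO3)[C@@]2(C)CCCC(C)(C)[C@H]12 | intermediate
8 | 13,13-(ethylenedioxy)-14,15-dinorlabd-8-en-6β-ol | O[C@@H]1CC(C)=C(CCC3(C)OCCO3)[C@@]2(C)CCCC(C)(C)[C@H]12 | intermediate
9 | 6β-acetoxy-13,13-(ethylenedioxy)-14,15-dinorlabd-8-ene | CC(=O)O[C@@H]1CC(C)=C(CCC3(C)OCCO3)[C@@]2(C)CCCC(C)(C)[C@H]12 | intermediate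
10 | 6β-acetoxy-14,15-dinorlabd-8-en-13-one | CC(=O)O[C@@H]1CC(C)=C(CCC(C)=O)[C@@]2(C)CCCC(C)(C)[C@H]12 | intermediate
11 | lithium 6β-acetoxy-14,15-dinorlabda-8,13(16)-dien-13-olate (kinetic enolate, formed in the flask in step 8) | CC(=O)O[C@@H]1CC(C)=C(CCC(=C)[O-])[C@@]2(C)CCCC(C)(C)[C@H]12.[Li+] | intermediate
12 | 6β-acetoxy-13-(trimethylsilyloxy)-14,15-dinorlabda-8,13(16)-diene (formed in the flask in step 8) | CC(=O)O[C@@H]1CC(C)=C(CCC(=C)O[Si](C)(C)C)[C@@]2(C)CCCC(C)(C)[C@H]12 | intermediate
13 | 6β-acetoxy-16-bromo-14,15-dinorlabd-8-en-13-one | CC(=O)O[C@@H]1CC(C)=C(CCC(=O)CBr)[C@@]2(C)CCCC(C)(C)[C@H]12 | intermediate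
14 | 6β-acetoxy-16-[(diethoxyphosphoryl)acetoxy]-14,15-dinorlabd-8-en-13-one | CC(=O)O[C@@H]1CC(C)=C(CCC(=O)COC(=O)CP(=O)(OCC)OCC)[C@@]2(C)CCCC(C)(C)[C@H]12 | intermediate
15 | 6β-acetoxylabda-8,13-dien-15,16-olide | CC(=O)O[C@@H]1CC(C)=C(CCC2=CC(=O)OC2)[C@@]2(C)CCCC(C)(C)[C@H]12 | target

**Step count**

Total steps: 10. Longest linear sequence: 10 steps (1 → 15); 2 enters in step 9.

**Steps most likely to fail**

Step 4. The dienolate may protonate at the γ-carbon, the β,γ-unsaturated ketone may reconjugate during quench and isolation, the exocyclic and endocyclic dienolates may not equilibrate fully, and the dienolate is sensitive to air. The fallback sets out from 5 and comes back to the route at 8. Dienolate 6, generated with KOt-Bu in THF/t-BuOH as in step 4, would be O-acetylated with Ac2O to the stable dienyl acetate 6-acetoxy-13,13-(ethylenedioxy)-14,15-dinorlabda-6,8-diene F1. NaBH4 in EtOH would then cleave the enol ester; the freed dienolate is protonated at C7 by the solvent and the β,γ-unsaturated ketone is reduced from the α-face as it forms. This is the classical borohydride reduction of steroidal dienol acetates to β,γ-unsaturated alcohols, and it replaces steps 4 and 5 without the free ketone ever accumulating.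

Step 8. NBS may transfer bromine to the C8=C9 bond or its allylic positions, and enolization may compete toward C12 or at the acetate. The fallback sets out from 10 and comes back at 14. Deprotonation of 10 with KN(SiMe3)2 in THF at −78 °C would give the potassium enolate F2, which would be hydroxylated at C16 by 2-(phenylsulfonyl)-3-phenyloxaziridine, an oxygen-transfer reagent that leaves olefins alone, to give 6β-acetoxy-16-hydroxy-14,15-dinorlabd-8-en-13-one F3. Steglich esterification of F3 with 2 (DCC, DMAP, CH2Cl2) would then give 14 with no electrophilic halogen in the sequence.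

Step 10. DBU may enolize the α-acyloxy ketone toward C16, leading to acyl migration or loss of the acyloxy group; a slow ring closure would allow intermolecular olefination; and the new olefin may be shifted out of conjugation by the base. The fallback sets out from 13 and comes back at 15, forming the same C13=C14 bond by an intramolecular Wittig olefination. Displacement of the bromide of 13 by chloroacetic acid with Cs2CO3 in DMF would give 6β-acetoxy-16-(chloroacetoxy)-14,15-dinorlabd-8-en-13-one F4. PPh3 in MeCN at 60 °C would convert it into the phosphonium chloride 6β-acetoxy-16-[(triphenylphosphonio)acetoxy]-14,15-dinorlabd-8-en-13-one chloride F5. K2CO3 in CH2Cl2 would then generate the ester-stabilized ylide, which olefinates the C13 ketone within the five-membered ring and gives 15 without an amidine base.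

**Further compounds**

F1 | step 4 | 6-acetoxy-13,13-(ethylenedioxy)-14,15-dinorlabda-6,8-diene | CC(=O)OC1=CC(C)=C(CCC3(C)OCCO3)[C@@]2(C)CCCC(C)(C)[C@H]12
F2 | step 8 | potassium 6β-acetoxy-14,15-dinorlabda-8,13(16)-dien-13-olate | CC(=O)O[C@@H]1CC(C)=C(CCC(=C)[O-])[C@@]2(C)CCCC(C)(C)[C@H]12.[K+]
F3 | step 8 | 6β-acetoxy-16-hydroxy-14,15-dinorlabd-8-en-13-one | CC(=O)O[C@@H]1CC(C)=C(CCC(=O)CO)[C@@]2(C)CCCC(C)(C)[C@H]12
F4 | step 10 | 6β-acetoxy-16-(chloroacetoxy)-14,15-dinorlabd-8-en-13-one | CC(=O)O[C@@H]1CC(C)=C(CCC(=O)COC(=O)CCl)[C@@]2(C)CCCC(C)(C)[C@H]12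
F5 | step 10 | 6β-acetoxy-16-[(triphenylphosphonio)acetoxy]-14,15-dinorlabd-8-en-13-one chloride | CC(=O)O[C@@H]1CC(C)=C(CCC(=O)COC(=O)C[P+](c3ccccc3)(c3ccccc3)c3ccccc3)[C@@]2(C)CCCC(C)(C)[C@H]12.[Cl-]
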